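## Retrosynthetic overview

1. The last C–C bond is a C(sp3)–C(sp2) Negishi coupling between iodo-lactone 10 (lactone ring plus side-chain carbons C1′–C3′) and (E)-alkenyl iodide 22 (furan, both trisubstituted alkenes, the (S)-carbinol); desilylation follows.
2. The only ring built is the γ-lactone (O1, C2(=O), C3, C4, C5); the furan ring is bought. The lactone closes in the key step, where CO2 is joined to a vinyl epoxide in one flask: the C2–C3 bond forms by carboxylation of the hydroborated vinyl group, and the O1–C5 bond forms when the new carboxylate opens the epoxide.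
3. Enabling feature: ring oxygen O1 sits on the quaternary carbon C5 (bearing CH3 and C4) directly beside the acetoxy carbon C1′. This anti-1,2-dioxygen pattern is the retron of an (E)-trisubstituted epoxide opened with inversion at C5 by a carboxylate. The carboxyl carbon C2 lies two CH2 groups (C3, C4) from C5, so it can come from CO2 and a vinyl group.
4. Both lactone-side stereocentres (C5, C1′) derive from one Shi epoxidation of a diene. The remote carbinol is set by catalytic asymmetric propargylation of but-2-ynal. The (E)-alkenes come from syn-carboalumination and syn-hydrozirconation of alkynes.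

Key step: step 4

## Route

Step 1
Reactants: 1 3-[(tert-butyldimethylsilyl)oxy]propanal
Product: 2 (2E)-5-[(tert-butyldimethylsilyl)oxy]-2-methylpent-2-enal
Conditions: Ph3P=C(CH3)CHO, toluene, 90 °C
Reagents that add atoms: 2-(triphenylphosphoranylidene)propanal, CC(C=O)=P(c1ccccc1)(c1ccccc1)c1ccccc1
Why: Wittig olefination with the stabilised formyl ylide should give the (E)-2-methyl enal selectively, and no stereocentre is formed.

Step 2
Reactants: 2 (2E)-5-[(tert-butyldimethylsilyl)oxy]-2-methylpent-2-enal
Product: 3 tert-butyldimethyl{[(3E)-4-methylhexa-3,5-dien-1-yl]oxy}silane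
Conditions: Ph3PCH3Br, KN(SiMe3)2, THF, 0 °C
Reagents that add atoms: methyltriphenylphosphonium bromide, C[P+](c1ccccc1)(c1ccccc1)c1ccccc1.[Br-]
Why: Wittig methylenation adds the non-stabilised ylide 1,2 to the enal carbonyl and leaves the (E)-trisubstituted alkene untouched, giving the 1,3-diene.

Step 3
Reactants: 3 tert-butyldimethyl{[(3E)-4-methylhexa-3,5-dien-1-yl]oxy}silane
Product: 4 (2R,3R)-3-{2-[(tert-butyldimethylsilyl)oxy]ethyl}-2-ethenyl-2-methyloxirane
Conditions: Shi ketone (D-fructose-derived, 0.3 equiv), Oxone (2KHSO5·KHSO4·K2SO4), K2CO3, Bu4NHSO4, MeCN/dimethoxymethane–aq. Na2B4O7/Na2EDTA (pH about 10.5), −5 to 0 °C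
Reagents that add atoms: potassium peroxymonosulfate (active component of Oxone), [K+].[O-]S(=O)(=O)OO
Why: Shi asymmetric epoxidation, in which the chiral dioxirane attacks the more electron-rich trisubstituted alkene of the diene through the spiro transition state, so catalyst control sets both oxirane stereocentres (2R,3R) while the vinyl group stays intact.

Step 4
Reactants: 4 (2R,3R)-3-{2-[(tert-butyldimethylsilyl)oxy]ethyl}-2-ethenyl-2-methyloxirane
Product: 8 (5S)-5-[(1R)-1,3-dihydroxypropyl]-5-methyloxolan-2-one, via alkylborane 5 (not isolated), via epoxy acid 6 (not isolated), via silyl ether lactone 7 (not isolated)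
Conditions: 9-BBN dimer (0.55 equiv), THF, 0 °C to rt; then (IPr)CuCl (5 mol%; IPr = 1,3-bis(2,6-diisopropylphenyl)imidazol-2-ylidene), LiOMe (1.1 equiv), CO2 (1 atm), 70 °C; then 2 M aq. HCl, THF, rt
Reagents that add atoms: carbon dioxide, O=C=O
Why: 9-BBN adds anti-Markovnikov to the only monosubstituted alkene to give primary alkylborane 5; LiOMe forms the borate, the primary alkyl group passes to (IPr)Cu, and the alkylcopper inserts CO2 (bond between the former vinyl CH2, lactone C3, and the CO2 carbon, lactone C2); on acidification the γ,δ-epoxy acid 6 cyclises by attack of the carboxyl oxygen on the protonated epoxide (bond O1–C5), after which the same aqueous acid cleaves the primary silyl ether of 7. The closest known reaction types are the copper-catalysed carboxylation of B-alkyl-9-BBN reagents with CO2 (formal reductive carboxylation of terminal alkenes) and the acid-promoted lactonisation of 4,5-epoxy acids. The γ-lactone closes in the 5-exo-tet mode. The quaternary stereocentre C5 is set by stereospecific anti opening (inversion at the tertiary epoxide carbon, relayed from the Shi epoxide), while the carbinol carbon C1′ keeps its epoxide C–O bond and its configuration. The step needs hydroboration of the vinyl group without reductive opening of the allylic epoxide, and attack at the tertiary rather than the secondary epoxide carbon; the bulky, weakly Lewis-acidic 9-BBN in THF with early conversion to the borate should secure the first, and the coincidence of the 5-exo (over 6-endo) and Markovnikov (tertiary carbon) preferences the second.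

Step 5
Reactants: 8 (5S)-5-[(1R)-1,3-dihydroxypropyl]-5-methyloxolan-2-one
Product: 9 (5S)-5-[(1R)-1-hydroxy-3-iodopropyl]-5-methyloxolan-2-one
Conditions: I2, PPh3, imidazole, CH2Cl2, 0 °C
Reagents that add atoms: iodine, II
Why: Appel-type iodination should convert only the unhindered primary alcohol, the secondary carbinol next to the quaternary centre being too hindered for SN2 displacement.

Step 6
Reactants: 9 (5S)-5-[(1R)-1-hydroxy-3-iodopropyl]-5-methyloxolan-2-one
Product: 10 (1R)-3-iodo-1-[(2S)-2-methyl-5-oxooxolan-2-yl]propyl acetate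
Conditions: Ac2O, DMAP (cat.), pyridine, CH2Cl2, 0 °C to rt
Reagents that add atoms: acetic anhydride, CC(=O)OC(C)=O
Why: DMAP-catalysed acylation of the secondary alcohol installs the acetate without touching the stereocentres or the primary iodide.

Step 7
Reactants: 11 but-2-yn-1-ol
Product: 12 but-2-ynal
Conditions: MnO2 (activated), CH2Cl2, rt; filtered solution used directly
Reagents that add atoms: none
Why: MnO2 oxidises the activated propargylic alcohol to the ynal without over-oxidation.

Step 8
Reactants: 12 but-2-ynal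
Product: 13 (4S)-hepta-1,5-diyn-4-ol
Conditions: allenylB(pin), (S)-TRIP [(S)-3,3′-bis(2,4,6-triisopropylphenyl)-1,1′-binaphthyl-2,2′-diyl hydrogen phosphate] (10 mol%), 4 Å molecular sieves, toluene, −20 °C
Reagents that add atoms: allenylboronic acid pinacol ester, C=C=CB1OC(C)(C)C(C)(C)O1
Why: Chiral phosphoric acid-catalysed propargylboration, in which the allenylboronate adds through a closed six-membered SE2′ transition state to the Si face selected by the catalyst and so sets the (S)-carbinol; (S)-TRIP is chosen on the expectation that its antipode gives (R)-carbinols from aldehydes with the same priority pattern (O > sp- or sp2-carbon > CH2 > H).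

Step 9
Reactants: 13 (4S)-hepta-1,5-diyn-4-ol
Product: 15 (1E,4S)-1-iodo-2-methylhept-1-en-5-yn-4-ol, via alkenylalane 14 (not isolated)
Conditions: AlMe3 (3 equiv), Cp2ZrCl2 (0.25 equiv), CH2Cl2, 0 °C to rt; then I2, THF, −30 to 0 °C; aq. NaHCO3/Na2S2O3 work-up
Reagents that add atoms: trimethylaluminium, C[Al](C)C; iodine, II
Why: Zirconium-catalysed carboalumination (Negishi) adds CH3–Al syn across the terminal alkyne with aluminium at the terminus, and iodinolysis with retention should give the (E)-2-methylalkenyl iodide, the internal alkyne reacting far more slowly.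

Step 10
Reactants: 16 furan-3-carbaldehyde
Product: 17 3-ethenylfuran
Conditions: Ph3PCH3Br, n-BuLi, Et2O, 0 °C to rt; distilled and used as a solution
Reagents that add atoms: methyltriphenylphosphonium bromide, C[P+](c1ccccc1)(c1ccccc1)c1ccccc1.[Br-]
Why: Wittig methylenation of the heteroaromatic aldehyde gives the vinylfuran.

Step 11
Reactants: 17 3-ethenylfuran; 15 (1E,4S)-1-iodo-2-methylhept-1-en-5-yn-4-ol
Product: 19 (4S,6E)-9-(furan-3-yl)-6-methylnon-6-en-2-yn-4-ol, via alkylborane 18 (not isolated)
Conditions: 9-BBN dimer (0.5 equiv per alkene, no excess), THF, 0 °C to rt; then 15, Pd(dppf)Cl2 (5 mol%), AsPh3, Cs2CO3, DMF/H2O, rt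
Reagents that add atoms: none
Why: B-alkyl Suzuki–Miyaura coupling, in which 9-BBN adds anti-Markovnikov to the vinylfuran and the primary alkyl group is coupled with the alkenyl iodide with retention of the (E)-geometry.

Step 12
Reactants: 19 (4S,6E)-9-(furan-3-yl)-6-methylnon-6-en-2-yn-4-ol
Product: 20 tert-butyl{[(4S,6E)-9-(furan-3-yl)-6-methylnon-6-en-2-yn-4-yl]oxy}dimethylsilane
Conditions: TBSCl, imidazole, DMF, rt
Reagents that add atoms: tert-butyldimethylsilyl chloride, CC(C)(C)[Si](C)(C)Cl
Why: Standard silylation protects the carbinol for the hydrozirconation and the organozinc coupling and leaves the stereocentre untouched.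

Step 13
Reactants: 20 tert-butyl{[(4S,6E)-9-(furan-3-yl)-6-methylnon-6-en-2-yn-4-yl]oxy}dimethylsilane
Product: 22 tert-butyl{[(2E,4S,6E)-9-(furan-3-yl)-2-iodo-6-methylnona-2,6-dien-4-yl]oxy}dimethylsilane, via alkenylzirconocene 21 (not isolated)
Conditions: Cp2Zr(H)Cl (1.8 equiv), THF, rt to 40 °C; then I2, 0 °C
Reagents that add atoms: iodine, II
Why: Hydrozirconation with the Schwartz reagent is a syn addition that, with excess reagent (thermodynamic control), places zirconium on the methyl-bearing alkyne carbon remote from the bulky silyloxy-bearing centre, and iodinolysis with retention should give the (E)-2-iodoalkene.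

Step 14
Reactants: 10 (1R)-3-iodo-1-[(2S)-2-methyl-5-oxooxolan-2-yl]propyl acetate; 22 tert-butyl{[(2E,4S,6E)-9-(furan-3-yl)-2-iodo-6-methylnona-2,6-dien-4-yl]oxy}dimethylsilane
Product: 24 (1R,4E,6S,8E)-6-[(tert-butyldimethylsilyl)oxy]-11-(furan-3-yl)-4,8-dimethyl-1-[(2S)-2-methyl-5-oxooxolan-2-yl]undeca-4,8-dien-1-yl acetate, via alkylzinc iodide 23 (not isolated)
Conditions: 10, Zn dust (activated with Me3SiCl and BrCH2CH2Br), LiCl, THF, 35 °C; then 22, Pd(dppf)Cl2 (5 mol%), THF/DMA, 40 °C
Reagents that add atoms: none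
Why: LiCl-assisted zinc insertion into the primary iodide (tolerant of ester and lactone) followed by palladium-catalysed Negishi coupling joins C(sp3) to C(sp2) with retention of the alkenyl iodide geometry and without touching any stereocentre.

Step 15
Reactants: 24 (1R,4E,6S,8E)-6-[(tert-butyldimethylsilyl)oxy]-11-(furan-3-yl)-4,8-dimethyl-1-[(2S)-2-methyl-5-oxooxolan-2-yl]undeca-4,8-dien-1-yl acetate
Product: 25 15-acetylirciformonin B, (1R,4E,6S,8E)-11-(furan-3-yl)-6-hydroxy-4,8-dimethyl-1-[(2S)-2-methyl-5-oxooxolan-2-yl]undeca-4,8-dien-1-yl acetate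
Conditions: HF·pyridine, pyridine, THF, 0 °C to rt
Reagents that add atoms: none
Why: Buffered fluoride desilylation frees the allylic alcohol under conditions that should spare the acetate, the lactone and the furan.

## Compound list

1 | 3-[(tert-butyldimethylsilyl)oxy]propanal | O=CCCO[Si](C)(C)C(C)(C)C | starting material
2 | (2E)-5-[(tert-butyldimethylsilyl)oxy]-2-methylpent-2-enal | O=C/C(C)=C/CCO[Si](C)(C)C(C)(C)C | intermediate
3 | tert-butyldimethyl{[(3E)-4-methylhexa-3,5-dien-1-yl]oxy}silane | C=C/C(C)=C/CCO[Si](C)(C)C(C)(C)C | intermediate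
4 | (2R,3R)-3-{2-[(tert-butyldimethylsilyl)oxy]ethyl}-2-ethenyl-2-methyloxirane | C=C[C@@]1(C)O[C@@H]1CCO[Si](C)(C)C(C)(C)C | intermediate
5 | 9-{2-[(2R,3R)-3-{2-[(tert-butyldimethylsilyl)oxy]ethyl}-2-methyloxiran-2-yl]ethyl}-9-borabicyclo[3.3.1]nonane | B1(CC[C@@]2(C)O[C@@H]2CCO[Si](C)(C)C(C)(C)C)C2CCCC1CCC2 | intermediate
6 | 3-[(2R,3R)-3-{2-[(tert-butyldimethylsilyl)oxy]ethyl}-2-methyloxiran-2-yl]propanoic acid (formed as its lithium salt, free acid on acidification) | OC(=O)CC[C@@]1(C)O[C@@H]1CCO[Si](C)(C)C(C)(C)C | intermediate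
7 | (5S)-5-{(1R)-3-[(tert-butyldimethylsilyl)oxy]-1-hydroxypropyl}-5-methyloxolan-2-one | O[C@H](CCO[Si](C)(C)C(C)(C)C)[C@]1(C)CCC(=O)O1 | intermediate
8 | (5S)-5-[(1R)-1,3-dihydroxypropyl]-5-methyloxolan-2-one | O[C@H](CCO)[C@]1(C)CCC(=O)O1 | intermediate
9 | (5S)-5-[(1R)-1-hydroxy-3-iodopropyl]-5-methyloxolan-2-one | O[C@H](CCI)[C@]1(C)CCC(=O)O1 | intermediate
10 | (1R)-3-iodo-1-[(2S)-2-methyl-5-oxooxolan-2-yl]propyl acetate | CC(=O)O[C@H](CCI)[C@]1(C)CCC(=O)O1 | intermediate
11 | but-2-yn-1-ol | CC#CCO | starting material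
12 | but-2-ynal | CC#CC=O | intermediate
13 | (4S)-hepta-1,5-diyn-4-ol | CC#C[C@@H](O)CC#C | intermediate
14 | {(1E,4S)-4-[(dimethylalumanyl)oxy]-2-methylhept-1-en-5-yn-1-yl}dimethylalumane | CC#C[C@@H](O[Al](C)C)C/C(C)=C/[Al](C)C | intermediate
15 | (1E,4S)-1-iodo-2-methylhept-1-en-5-yn-4-ol | CC#C[C@@H](O)C/C(C)=C/I | intermediate
16 | furan-3-carbaldehyde | O=Cc1ccoc1 | starting material
17 | 3-ethenylfuran | C=Cc1ccoc1 | intermediate
18 | 9-[2-(furan-3-yl)ethyl]-9-borabicyclo[3.3.1]nonane | B1(CCc2ccoc2)C2CCCC1CCC2 | intermediate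
19 | (4S,6E)-9-(furan-3-yl)-6-methylnon-6-en-2-yn-4-ol | CC#C[C@@H](O)C/C(C)=C/CCc1ccoc1 | intermediate
20 | tert-butyl{[(4S,6E)-9-(furan-3-yl)-6-methylnon-6-en-2-yn-4-yl]oxy}dimethylsilane | CC#C[C@@H](O[Si](C)(C)C(C)(C)C)C/C(C)=C/CCc1ccoc1 | intermediate
21 | chlorobis(cyclopentadienyl){(2E,4S,6E)-4-[(tert-butyldimethylsilyl)oxy]-9-(furan-3-yl)-6-methylnona-2,6-dien-2-yl}zirconium | Cl[Zr](C1C=CC=C1)(C1C=CC=C1)/C(C)=C/[C@@H](O[Si](C)(C)C(C)(C)C)C/C(C)=C/CCc1ccoc1 | intermediate
22 | tert-butyl{[(2E,4S,6E)-9-(furan-3-yl)-2-iodo-6-methylnona-2,6-dien-4-yl]oxy}dimethylsilane | I/C(C)=C/[C@@H](O[Si](C)(C)C(C)(C)C)C/C(C)=C/CCc1ccoc1 | intermediate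
23 | {(3R)-3-acetoxy-3-[(2S)-2-methyl-5-oxooxolan-2-yl]propyl}zinc iodide | CC(=O)O[C@H](CC[Zn]I)[C@]1(C)CCC(=O)O1 | intermediate
24 | (1R,4E,6S,8E)-6-[(tert-butyldimethylsilyl)oxy]-11-(furan-3-yl)-4,8-dimethyl-1-[(2S)-2-methyl-5-oxooxolan-2-yl]undeca-4,8-dien-1-yl acetate | CC(=O)O[C@H](CC/C(C)=C/[C@@H](O[Si](C)(C)C(C)(C)C)C/C(C)=C/CCc1ccoc1)[C@]1(C)CCC(=O)O1 | intermediate
25 | 15-acetylirciformonin B, (1R,4E,6S,8E)-11-(furan-3-yl)-6-hydroxy-4,8-dimethyl-1-[(2S)-2-methyl-5-oxooxolan-2-yl]undeca-4,8-dien-1-yl acetate | CC(=O)O[C@H](CC/C(C)=C/[C@@H](O)C/C(C)=C/CCc1ccoc1)[C@]1(C)CCC(=O)O1 | target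

## Step count and risks

Total step count: 15.
Longest linear sequence: 8 steps (1 → 2 → 3 → 4 → 8 → 9 → 10 → 24 → 25; the branch 11 → 12 → 13 → 15 → 19 → 20 → 22 → 24 → 25 is equally long).

Steps most likely to fail:

**Step 4 (key step).** During hydroboration the borane may open the allylic epoxide reductively (hydride delivery to the vinyl terminus with C–O cleavage) or isomerise it as a Lewis acid. As the borate it may also undergo 1,3-elimination to a cyclopropane before carbon dioxide is captured. The fallback sets out from diene 3 and comes back at diol lactone 8; the order of events is inverted so that the borane never meets the epoxide. Diene 3 is hydroborated with 9-BBN at the terminal vinyl group to give 9-[(3E)-6-{[tert-butyl(dimethyl)silyl]oxy}-3-methylhex-3-en-1-yl]-9-borabicyclo[3.3.1]nonane F1. This is carboxylated under the same (IPr)CuCl/LiOMe/CO2 conditions to (4E)-7-{[tert-butyl(dimethyl)silyl]oxy}-4-methylhept-4-enoic acid F2. Shi epoxidation of F2 under the conditions of step 3, followed by acidification, should give epoxy acid 6, which lactonises to 7 and is desilylated to 8 as in step 4. The two bonds are then made in separate operations, each with direct precedent.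

**Step 8.** Enantiofacial discrimination may be poor, because the rod-like propynyl group gives the catalyst pocket little steric bias, or the sense of induction may be opposite to the one assumed. The fallback sets out from carbinol 19 of insufficient enantiomeric purity and comes back at 19; the stereocentre is set by reduction instead of by C–C bond formation. Carbinol 19 is oxidised with MnO2 to (6E)-9-(furan-3-yl)-6-methylnon-6-en-2-yn-4-one F3. Noyori asymmetric transfer hydrogenation with Ru[(S,S)-TsDPEN](p-cymene) in i-PrOH treats the alkyne like the aryl group of acetophenone and should return (S)-19 in high enantiomeric purity.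

**Step 3.** Regio- or enantioselectivity of the dioxirane on the conjugated diene may be incomplete, and the acid-labile vinyl epoxide may be lost during isolation. The fallback sets out from enal 2 and comes back at vinyl epoxide 4. Luche reduction of 2 (NaBH4, CeCl3·7H2O, MeOH) gives (2E)-5-{[tert-butyl(dimethyl)silyl]oxy}-2-methylpent-2-en-1-ol F4. Sharpless asymmetric epoxidation (Ti(OiPr)4, D-(−)-diethyl tartrate, t-BuOOH, 4 Å molecular sieves, CH2Cl2, −20 °C) gives [(2R,3R)-3-(2-{[tert-butyl(dimethyl)silyl]oxy}ethyl)-2-methyloxiran-2-yl]methanol F5. Parikh–Doering oxidation (SO3·pyridine, DMSO, i-Pr2NEt) gives (2S,3R)-3-(2-{[tert-butyl(dimethyl)silyl]oxy}ethyl)-2-methyloxirane-2-carbaldehyde F6, which has no epimerisable α-hydrogen. Wittig methylenation of F6 gives 4.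

## Further compounds

F1 | step 4 | 9-[(3E)-6-{[tert-butyl(dimethyl)silyl]oxy}-3-methylhex-3-en-1-yl]-9-borabicyclo[3.3.1]nonane | B1(CC/C(C)=C/CCO[Si](C)(C)C(C)(C)C)C2CCCC1CCC2
F2 | step 4 | (4E)-7-{[tert-butyl(dimethyl)silyl]oxy}-4-methylhept-4-enoic acid | OC(=O)CC/C(C)=C/CCO[Si](C)(C)C(C)(C)C
F3 | step 8 | (6E)-9-(furan-3-yl)-6-methylnon-6-en-2-yn-4-one | CC#CC(=O)C/C(C)=C/CCc1ccoc1
F4 | step 3 | (2E)-5-{[tert-butyl(dimethyl)silyl]oxy}-2-methylpent-2-en-1-ol | OC/C(C)=C/CCO[Si](C)(C)C(C)(C)C
F5 | step 3 | [(2R,3R)-3-(2-{[tert-butyl(dimethyl)silyl]oxy}ethyl)-2-methyloxiran-2-yl]methanol | OC[C@@]1(C)O[C@@H]1CCO[Si](C)(C)C(C)(C)C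
F6 | step 3 | (2S,3R)-3-(2-{[tert-butyl(dimethyl)silyl]oxy}ethyl)-2-methyloxirane-2-carbaldehyde | O=C[C@@]1(C)O[C@@H]1CCO[Si](C)(C)C(C)(C)C
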